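## Retrosynthetic overview
1. The target comes from its bis-MOM ether by a final unmasking of both phenols. No ring is formed in the route, because both benzene rings are bought (ring A as 2,4-dihydroxyacetophenone, ring B as methyl 4-hydroxybenzoate).
2. The CO–CH2 bond of the 1,3-diketone is cut by a crossed Claisen condensation between the ring-A methyl ketone and the ring-B methyl ester.
3. The 2-OMe/4-OH pattern is set by masking the free 4-OH first, which the chelated 2-OH allows, and then methylating the 2-OH.
4. The prenyl group is cut inside the chain (ArCH2–CH=CMe2) into an o-quinone methide CH2 and isobutenylboronic acid. This is the proposed new deaminative boron-to-carbon alkenyl transfer.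
5. The o-quinone methide precursor is the C3-selective phenolic Mannich base of 2,4-dihydroxyacetophenone.

Assumption: the SMILES holds no stereocentre and no stereogenic double bond, so the target is achiral and there is no enantiomer to select. It is drawn as the diketo tautomer, although the chelated enol will dominate.

## Route

Step 1
Reactants: 1 2,4-dihydroxyacetophenone; 2 bis(dimethylamino)methane
Product: 3 1-{3-[(dimethylamino)methyl]-2,4-dihydroxyphenyl}ethanone
Conditions: 2 (1.05 equiv), 1,4-dioxane, 90 °C, 3 h
Reagents that add atoms: none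
Why: Phenolic Mannich reaction with a preformed aminal; C3 lies ortho to both OH groups, is favoured by the bond fixation of the 2-OH···O=C chelate and is the most nucleophilic ring carbon under non-acidic conditions, and one equivalent of aminal leaves C5 and the methyl ketone untouched.

Step 2
Reactants: 3 1-{3-[(dimethylamino)methyl]-2,4-dihydroxyphenyl}ethanone; 4 (2-methylprop-1-en-1-yl)boronic acid
Product: 8 1-[2,4-dihydroxy-3-(3-methylbut-2-en-1-yl)phenyl]ethanone, via boronate chelate 5 (not isolated), via boron-bound quinone methide 6 (not isolated), via aryloxyborane 7 (not isolated)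
Conditions: 4 (1.5 equiv), 4 Å MS, toluene, 105 °C, 12 h; then H2O
Reagents that add atoms: none
Why: Proposed new method: metal-free deaminative alkenylation of a phenolic Mannich base, in which 3 condenses with 4 to the six-membered N→B chelate 5 whose nitrogen is quaternised (a better leaving group) and whose boron is a nucleophilic "ate" centre; C–N heterolysis gives the O-boron-bound o-quinone methide 6, the isobutenyl group shifts from boron to the exocyclic CH2 through a six-membered transition state driven by rearomatisation to give 7, and water cleaves the B–O bond; ipso transfer at the alkenyl carbon excludes the reverse-prenyl isomer and O-prenylation, the site was fixed in step 1, and no stereocentre is formed; the closest known reaction types are the Petasis borono-Mannich reaction and the addition of alkenylboronates to aryl-substituted o-quinone methides, neither of which, to my knowledge, has been shown on an unsubstituted o-quinone methide released from a Mannich base to assemble a prenyl group.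

Step 3
Reactants: 8 1-[2,4-dihydroxy-3-(3-methylbut-2-en-1-yl)phenyl]ethanone
Product: 9 1-[2-hydroxy-4-(methoxymethoxy)-3-(3-methylbut-2-en-1-yl)phenyl]ethanone
Conditions: MOMCl (1.1 equiv), K2CO3 (2 equiv), acetone, 0 °C to rt
Reagents that add atoms: chloromethyl methyl ether (MOMCl), COCCl
Why: Williamson-type O-alkylation; the 2-OH is tied up in the hydrogen bond to the acetyl group, so only the more acidic free 4-OH reacts.

Step 4
Reactants: 9 1-[2-hydroxy-4-(methoxymethoxy)-3-(3-methylbut-2-en-1-yl)phenyl]ethanone
Product: 10 1-[2-methoxy-4-(methoxymethoxy)-3-(3-methylbut-2-en-1-yl)phenyl]ethanone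
Conditions: MeI (3 equiv), K2CO3 (3 equiv), DMF, 45 °C
Reagents that add atoms: iodomethane (MeI), CI
Why: Williamson O-methylation of the only remaining phenol in a polar aprotic solvent that breaks the chelate; K2CO3 is too weak to enolise the ketone, and the MOM ether and the alkene are inert.

Step 5
Reactants: 11 methyl 4-hydroxybenzoate
Product: 12 methyl 4-(methoxymethoxy)benzoate
Conditions: MOMCl (1.2 equiv), K2CO3 (2 equiv), acetone, rt
Reagents that add atoms: chloromethyl methyl ether (MOMCl), COCCl
Why: Williamson-type O-alkylation of a simple phenol; masking prevents formation of a phenoxide that would deactivate the ester in step 6.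

Step 6
Reactants: 10 1-[2-methoxy-4-(methoxymethoxy)-3-(3-methylbut-2-en-1-yl)phenyl]ethanone; 12 methyl 4-(methoxymethoxy)benzoate
Product: 15 1-[2-methoxy-4-(methoxymethoxy)-3-(3-methylbut-2-en-1-yl)phenyl]-3-[4-(methoxymethoxy)phenyl]propane-1,3-dione, via sodium enolate 13 (not isolated), via sodium diketonate 14 (not isolated)
Conditions: NaH (3 equiv), 12 (1.5 equiv), THF, 0 to 65 °C; then AcOH, 0 °C
Reagents that add atoms: none
Why: Crossed Claisen condensation; the ester has no α-hydrogen, only the methyl ketone can enolise, and irreversible deprotonation of the product to 14 pulls the equilibrium forward, while the MOM, OMe and prenyl groups are stable to base.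

Step 7
Reactants: 15 1-[2-methoxy-4-(methoxymethoxy)-3-(3-methylbut-2-en-1-yl)phenyl]-3-[4-(methoxymethoxy)phenyl]propane-1,3-dione
Product: 16 1-[4-hydroxy-2-methoxy-3-(3-methylbut-2-en-1-yl)phenyl]-3-(4-hydroxyphenyl)propane-1,3-dione (target)
Conditions: cat. conc. HCl, MeOH, 40 °C, stopped at full conversion
Reagents that add atoms: none
Why: Acid-catalysed acetal exchange (MOM cleavage); phenolic MOM ethers cleave at an acidity below that needed to protonate the trisubstituted alkene, and the 2-OMe group blocks cyclisation to a flavone.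

## Compound list
1 | 1-(2,4-dihydroxyphenyl)ethanone (2,4-dihydroxyacetophenone) | CC(=O)c1ccc(O)cc1O | starting material
2 | N,N,N',N'-tetramethylmethanediamine (bis(dimethylamino)methane) | CN(C)CN(C)C | starting material
3 | 1-{3-[(dimethylamino)methyl]-2,4-dihydroxyphenyl}ethanone | CC(=O)c1ccc(O)c(CN(C)C)c1O | intermediate
4 | (2-methylprop-1-en-1-yl)boronic acid | CC(C)=CB(O)O | starting material
5 | cyclic N→B boronate chelate of 3 and 4 (six-membered O–B–N–CH2–C3–C4 ring; B carries OH and isobutenyl; formed in situ) | C[N+]1(C)Cc2c(O)c(C(C)=O)ccc2O[B-]1(O)C=C(C)C | intermediate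
6 | 4-acetyl-3-hydroxy-2-methylidenecyclohexa-3,5-dien-1-one with its carbonyl O bound to B(OH)(NMe2)(isobutenyl) (formed in situ) | C=C1C(O)=C(C(C)=O)C=CC1=[O+][B-](O)(N(C)C)C=C(C)C | intermediate
7 | 1-{4-[(dimethylamino)(hydroxy)boranyl]oxy-2-hydroxy-3-(3-methylbut-2-en-1-yl)phenyl}ethanone (formed in situ) | CC(=O)c1ccc(OB(O)N(C)C)c(CC=C(C)C)c1O | intermediate
8 | 1-[2,4-dihydroxy-3-(3-methylbut-2-en-1-yl)phenyl]ethanone | CC(=O)c1ccc(O)c(CC=C(C)C)c1O | intermediate
9 | 1-[2-hydroxy-4-(methoxymethoxy)-3-(3-methylbut-2-en-1-yl)phenyl]ethanone | CC(=O)c1ccc(OCOC)c(CC=C(C)C)c1O | intermediate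
10 | 1-[2-methoxy-4-(methoxymethoxy)-3-(3-methylbut-2-en-1-yl)phenyl]ethanone | CC(=O)c1ccc(OCOC)c(CC=C(C)C)c1OC | intermediate
11 | methyl 4-hydroxybenzoate | COC(=O)c1ccc(O)cc1 | starting material
12 | methyl 4-(methoxymethoxy)benzoate | COCOc1ccc(cc1)C(=O)OC | intermediate
13 | sodium enolate of 10 (formed in situ) | [Na+].C=C([O-])c1ccc(OCOC)c(CC=C(C)C)c1OC | intermediate
14 | sodium salt of 15 (formed in situ) | [Na+].COCOc1ccc(cc1)C(=O)[CH-]C(=O)c1ccc(OCOC)c(CC=C(C)C)c1OC | intermediate
15 | 1-[2-methoxy-4-(methoxymethoxy)-3-(3-methylbut-2-en-1-yl)phenyl]-3-[4-(methoxymethoxy)phenyl]propane-1,3-dione | COCOc1ccc(cc1)C(=O)CC(=O)c1ccc(OCOC)c(CC=C(C)C)c1OC | intermediate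
16 | 1-[4-hydroxy-2-methoxy-3-(3-methylbut-2-en-1-yl)phenyl]-3-(4-hydroxyphenyl)propane-1,3-dione | COc1c(C(=O)CC(=O)c2ccc(O)cc2)ccc(O)c1CC=C(C)C | target

## Step count and risks
Total step count: 7. Longest linear sequence: 6 (steps 1, 2, 3, 4, 6, 7, starting from 1).

**Step 2 (proposed new step).**
- Risks: C–N ionisation may be slow because the acetyl group weakens the phenolic push. The boronic acid may protodeboronate, and the quinone methide may oligomerise.
- Fallback (known chemistry, sets out from 1 and comes back at 8): the free 4-OH of 1 is alkylated with 3-chloro-3-methylbut-1-yne (K2CO3, KI, cat. CuI, acetone, reflux) to 1-[2-hydroxy-4-(2-methylbut-3-yn-2-yloxy)phenyl]ethanone F1. Lindlar semihydrogenation (H2, Pd/CaCO3/Pb, quinoline, EtOAc, rt) gives 1-[2-hydroxy-4-(2-methylbut-3-en-2-yloxy)phenyl]ethanone F2. Heating in N,N-diethylaniline at 130 °C triggers the aromatic Claisen rearrangement, which the 2-OH chelate steers to C3, and this gives 8.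

**Step 6.**
- Risks: a hindered, electron-rich ketone enolate meets an electron-rich ester. This may lead to slow acylation, ketone self-condensation or retro-Claisen cleavage.
- Fallback (sets out from 10 and comes back at 15): 10 is deprotonated with LDA (THF, −78 °C) and added to 4-(methoxymethoxy)benzaldehyde F3. This gives the racemic aldol 3-hydroxy-1-[2-methoxy-4-(methoxymethoxy)-3-(3-methylbut-2-en-1-yl)phenyl]-3-[4-(methoxymethoxy)phenyl]propan-1-one F4. Its carbinol is oxidised with Dess–Martin periodinane (NaHCO3, CH2Cl2, 0 °C to rt) to 15, which removes the transient stereocentre.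

**Step 7.**
- Risks: acid may close the 4-OH onto the prenyl group to form a 2,2-dimethylchroman, or may add MeOH to the alkene.
- Fallback (acid-free silyl strategy, sets out from 8 and 11 and comes back at 16): 8 is silylated at the free 4-OH (TIPSCl, imidazole, DMF) to 1-[2-hydroxy-3-(3-methylbut-2-en-1-yl)-4-(triisopropylsilyloxy)phenyl]ethanone F5. Methylation (MeI, K2CO3, acetone, reflux) gives 1-[2-methoxy-3-(3-methylbut-2-en-1-yl)-4-(triisopropylsilyloxy)phenyl]ethanone F6. In parallel, 11 is silylated in the same way to methyl 4-(triisopropylsilyloxy)benzoate F7. The two are joined by a LiHMDS-mediated crossed Claisen condensation (THF, 0 to 50 °C) to 1-[2-methoxy-3-(3-methylbut-2-en-1-yl)-4-(triisopropylsilyloxy)phenyl]-3-[4-(triisopropylsilyloxy)phenyl]propane-1,3-dione F8. TBAF buffered with AcOH (THF, 0 °C) then frees both phenols to give 16.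

## Further compounds
F1 | step 2 | 1-[2-hydroxy-4-(2-methylbut-3-yn-2-yloxy)phenyl]ethanone | CC(=O)c1ccc(OC(C)(C)C#C)cc1O
F2 | step 2 | 1-[2-hydroxy-4-(2-methylbut-3-en-2-yloxy)phenyl]ethanone | CC(=O)c1ccc(OC(C)(C)C=C)cc1O
F3 | step 6 | 4-(methoxymethoxy)benzaldehyde | COCOc1ccc(C=O)cc1
F4 | step 6 | 3-hydroxy-1-[2-methoxy-4-(methoxymethoxy)-3-(3-methylbut-2-en-1-yl)phenyl]-3-[4-(methoxymethoxy)phenyl]propan-1-one (racemic) | COCOc1ccc(cc1)C(O)CC(=O)c1ccc(OCOC)c(CC=C(C)C)c1OC
F5 | step 7 | 1-[2-hydroxy-3-(3-methylbut-2-en-1-yl)-4-(triisopropylsilyloxy)phenyl]ethanone | CC(=O)c1ccc(O[Si](C(C)C)(C(C)C)C(C)C)c(CC=C(C)C)c1O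
F6 | step 7 | 1-[2-methoxy-3-(3-methylbut-2-en-1-yl)-4-(triisopropylsilyloxy)phenyl]ethanone | CC(=O)c1ccc(O[Si](C(C)C)(C(C)C)C(C)C)c(CC=C(C)C)c1OC
F7 | step 7 | methyl 4-(triisopropylsilyloxy)benzoate | COC(=O)c1ccc(O[Si](C(C)C)(C(C)C)C(C)C)cc1
F8 | step 7 | 1-[2-methoxy-3-(3-methylbut-2-en-1-yl)-4-(triisopropylsilyloxy)phenyl]-3-[4-(triisopropylsilyloxy)phenyl]propane-1,3-dione | COc1c(C(=O)CC(=O)c2ccc(O[Si](C(C)C)(C(C)C)C(C)C)cc2)ccc(O[Si](C(C)C)(C(C)C)C(C)C)c1CC=C(C)C
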